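**Retrosynthetic overview**

1. Renealtin A comes from hydrogenolysis of its two O-benzyl ethers; the all-cis C2/C3/C5 triad comes from hydride addition to a cis-2,5-disubstituted oxolan-3-one on the face opposite both ring substituents, with MnO2 return of the side-chain carbinol to the aryl ketone.
2. Feature used: in the oxolane ring (O1, C2, C3, C4, C5) the benzylic carbon C1 sits on C2, between the ring oxygen O1 and the oxygen-bearing C3. This O1–C2(–C1)–C3(O) array is what a benzyl shift from an oxonium oxygen to the adjacent ylide carbon of a 3-oxo-oxolane leaves behind.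
3. Key disconnection (O1–C2 and C1–C2 together; the oxolane is the only ring formed): 2-arylmethyl-oxolan-3-one from an acyclic diazoketone that carries the migrating 4-benzyloxy-3-methoxybenzyl group on the C5 oxygen. Rhodium carbenoid, five-membered oxonium ylide, Stevens [1,2]-shift, then base equilibration of C2.
4. Diazoketone from a β-alkoxy keto acid, made by O-alkylation of a β-hydroxy keto ester with the benzylic trichloroacetimidate; aryl ketone by Negishi acylation of a 3-silyloxyglutarate half-ester chloride; C5 stereocentre from cinchona-catalysed desymmetrising methanolysis of 3-silyloxyglutaric anhydride.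

Key step: step 8

Remark (starting materials): 1-(benzyloxy)-4-bromo-2-methoxybenzene and [4-(benzyloxy)-3-methoxyphenyl]methanol are taken as purchasable; each is otherwise one K2CO3/BnBr benzylation away from 4-bromo-2-methoxyphenol or vanillyl alcohol.
Remark (sense of induction): (DHQD)2AQN is assumed to give the (S)-half-ester in step 1; should it give the (R)-half-ester, the pseudoenantiomer (DHQ)2AQN is used and nothing else changes.
Remark (locants): ring atoms are O1, C2 (arylmethyl carbon), C3 (carbonyl or carbinol), C4 and C5 (aroylmethyl carbon); C1 is the benzylic CH2 on C2.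

**Route**

Step 1
Reactants: 1 3-(tert-butyldimethylsilyloxy)glutaric anhydride
Product: 2 (3S)-3-[(tert-butyldimethylsilyl)oxy]-5-methoxy-5-oxopentanoic acid
Conditions: MeOH (10 equiv), (DHQD)2AQN (10 mol %), Et2O, −40 °C
Reagents that add atoms: methanol, CO
Why: Cinchona-alkaloid-catalysed desymmetrising alcoholysis of a prochiral cyclic anhydride, in which the chiral tertiary amine activates methanol by general-base catalysis towards one of the two enantiotopic carbonyl groups and so sets the silyloxy-bearing stereocentre (the future C5) as (S).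

Step 2
Reactants: 2 (3S)-3-[(tert-butyldimethylsilyl)oxy]-5-methoxy-5-oxopentanoic acid; 3 1-(benzyloxy)-4-bromo-2-methoxybenzene
Product: 7 methyl (3S)-5-[4-(benzyloxy)-3-methoxyphenyl]-3-[(tert-butyldimethylsilyl)oxy]-5-oxopentanoate, via acid chloride 4 (not isolated), via aryllithium 5 (not isolated), via arylzinc chloride 6 (not isolated)
Conditions: 2, (COCl)2, DMF (cat.), CH2Cl2, 0 °C to rt, evaporate; 3, n-BuLi, THF, −78 °C, then ZnCl2, −78 to 0 °C; combine, Pd(PPh3)4 (5 mol %), THF, 0 °C to rt
Reagents that add atoms: none
Why: Negishi acylation, in which zerovalent palladium inserts into the acyl chloride and the arylzinc chloride (from bromine–lithium exchange and transmetalation) transfers the aryl group, the weakly nucleophilic zinc reagent sparing the methyl ester, the silyl ether and the ketone formed and leaving the stereocentre untouched.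

Step 3
Reactants: 7 methyl (3S)-5-[4-(benzyloxy)-3-methoxyphenyl]-3-[(tert-butyldimethylsilyl)oxy]-5-oxopentanoate
Product: 8 methyl (3S)-5-[4-(benzyloxy)-3-methoxyphenyl]-3-hydroxy-5-oxopentanoate
Conditions: HF·pyridine, THF/pyridine, 0 °C to rt
Reagents that add atoms: none
Why: Fluoride-mediated desilylation under buffered acidic conditions cleaves the secondary silyl ether without the base-induced dehydration or retro-aldol cleavage to which a β-hydroxy ketone is prone.

Step 4
Reactants: 9 [4-(benzyloxy)-3-methoxyphenyl]methanol
Product: 10 [4-(benzyloxy)-3-methoxyphenyl]methyl 2,2,2-trichloroacetimidate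
Conditions: Cl3CCN, DBU (10 mol %), CH2Cl2, 0 °C
Reagents that add atoms: trichloroacetonitrile, N#CC(Cl)(Cl)Cl
Why: Base-catalysed addition of the benzylic alcohol to trichloroacetonitrile (imidate formation) is the standard activation of 4-alkoxybenzyl alcohols for acid-catalysed ether synthesis.

Step 5
Reactants: 8 methyl (3S)-5-[4-(benzyloxy)-3-methoxyphenyl]-3-hydroxy-5-oxopentanoate; 10 [4-(benzyloxy)-3-methoxyphenyl]methyl 2,2,2-trichloroacetimidate
Product: 11 methyl (3S)-5-[4-(benzyloxy)-3-methoxyphenyl]-3-{[4-(benzyloxy)-3-methoxyphenyl]methoxy}-5-oxopentanoate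
Conditions: Sc(OTf)3 (2 mol %), toluene, 0 °C
Reagents that add atoms: none
Why: Acid-catalysed O-benzylation with a trichloroacetimidate, in which the Lewis acid ionises the imidate to the stabilised 4-alkoxybenzyl cation that the secondary hydroxyl captures under non-basic conditions, so the β-oxygenated ketone and ester cannot eliminate and the C–O bond at the stereocentre is not broken.

Step 6
Reactants: 11 methyl (3S)-5-[4-(benzyloxy)-3-methoxyphenyl]-3-{[4-(benzyloxy)-3-methoxyphenyl]methoxy}-5-oxopentanoate
Product: 12 (3S)-5-[4-(benzyloxy)-3-methoxyphenyl]-3-{[4-(benzyloxy)-3-methoxyphenyl]methoxy}-5-oxopentanoic acid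
Conditions: Me3SnOH (5 equiv), ClCH2CH2Cl, 70 °C; then 0.1 M HCl wash
Reagents that add atoms: trimethyltin hydroxide, C[Sn](C)(C)O
Why: Trimethyltin hydroxide-mediated hydrolysis of a methyl ester runs through a neutral tin carboxylate and so avoids the E1cB loss of the alkoxy group (β to both the ester and the aryl ketone) that aqueous hydroxide would risk.

Step 7
Reactants: 12 (3S)-5-[4-(benzyloxy)-3-methoxyphenyl]-3-{[4-(benzyloxy)-3-methoxyphenyl]methoxy}-5-oxopentanoic acid
Product: 14 (4S)-6-[4-(benzyloxy)-3-methoxyphenyl]-4-{[4-(benzyloxy)-3-methoxyphenyl]methoxy}-1-diazohexane-2,6-dione, via mixed carbonic anhydride 13 (not isolated)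
Conditions: i-BuOCOCl, N-methylmorpholine, THF, −20 °C; then CH2N2 (excess), Et2O, 0 °C
Reagents that add atoms: diazomethane, C=[N+]=[N-]
Why: Acylation of diazomethane by a mixed carbonic anhydride (the first stage of an Arndt–Eistert sequence) gives the α-diazoketone without the hydrogen chloride of an acid chloride route, which the acid-labile 4-alkoxybenzyl ether would tolerate poorly.

Step 8
Reactants: 14 (4S)-6-[4-(benzyloxy)-3-methoxyphenyl]-4-{[4-(benzyloxy)-3-methoxyphenyl]methoxy}-1-diazohexane-2,6-dione
Product: 16 (5S)-5-{2-[4-(benzyloxy)-3-methoxyphenyl]-2-oxoethyl}-2-{[4-(benzyloxy)-3-methoxyphenyl]methyl}oxolan-3-one (mixture of C2 epimers), via oxonium ylide 15 (not isolated)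
Conditions: Rh2(OAc)4 (2 mol %), CH2Cl2, rt, slow addition of 14
Reagents that add atoms: none
Why: Rh2(OAc)4 expels N2 from 14 to give a rhodium carbenoid at the former diazo carbon (the future C2), and the ether oxygen on the stereogenic carbon, 1,5-related to it, adds to this carbon (O1–C2 bond) to give the cyclic oxonium ylide 15; homolysis of its O–CH2Ar bond to a solvent-caged pair of a 4-alkoxybenzyl radical and an α-oxo radical and recombination at carbon (C1–C2 bond) complete a Stevens [1,2]-shift. The closest known reaction type is exactly this dirhodium tetraacetate-catalysed conversion of β-benzyloxy α'-diazoketones into 2-benzyl-oxolan-3-ones. The one ring closed is the oxolan-3-one, formed by five-membered cyclisation of a heteroatom lone pair onto the metal carbenoid. The new stereocentre C2 is governed by which diastereotopic lone pair of oxygen attacks (benzyl syn or anti to the C5 side chain on the oxonium centre) and by retentive in-cage recombination, a relay expected to be only moderately selective, so C2 is not relied on here and is set thermodynamically in step 9, whereas C5 undergoes no bond change and keeps its configuration. The selectivities the step needs are ylide formation over C–H insertion or arene addition, secured by the five-membered geometry (the only C–H bonds in 1,5-relationship are the deactivated ones next to the aryl ketone, and the ketone oxygen and the arenes could be reached only through seven-membered or larger rings), and carbon- over oxygen-recombination of the radical pair, favoured by the carbon-centred spin density of the α-oxo radical and by rhodium, which sets the ylide free, in place of copper diketonates, whose metal-bound ylides are the ones prone to pass benzyl to the enolate oxygen.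

Step 9
Reactants: 16 (5S)-5-{2-[4-(benzyloxy)-3-methoxyphenyl]-2-oxoethyl}-2-{[4-(benzyloxy)-3-methoxyphenyl]methyl}oxolan-3-one (mixture of C2 epimers)
Product: 17 (2R,5S)-5-{2-[4-(benzyloxy)-3-methoxyphenyl]-2-oxoethyl}-2-{[4-(benzyloxy)-3-methoxyphenyl]methyl}oxolan-3-one (2,5-cis)
Conditions: DBU (0.2 equiv), CH2Cl2, 0 °C to rt; chromatography, trans isomer recycled
Reagents that add atoms: none
Why: Base-mediated epimerisation through the C2 enolate of the ring ketone (C2–H is α to both the carbonyl and O1) is expected to favour the 2,5-cis isomer, in which both substituents are pseudo-equatorial on the envelope, and separated trans isomer is resubmitted, the weak catalytic base and low temperature being chosen to stay below the threshold of retro-oxa-Michael opening at C5.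

Step 10
Reactants: 17 (2R,5S)-5-{2-[4-(benzyloxy)-3-methoxyphenyl]-2-oxoethyl}-2-{[4-(benzyloxy)-3-methoxyphenyl]methyl}oxolan-3-one
Product: 18 (2R,3R,5S)-5-{2-[4-(benzyloxy)-3-methoxyphenyl]-2-hydroxyethyl}-2-{[4-(benzyloxy)-3-methoxyphenyl]methyl}oxolan-3-ol (both epimers at the side-chain carbinol)
Conditions: LiBH(s-Bu)3 (3 equiv), THF, −78 °C; then NaOH aq., H2O2, 0 °C
Reagents that add atoms: none
Why: Reduction with the bulky trialkylborohydride delivers hydride to the C3 carbonyl from the face anti to the cis C2 and C5 substituents, giving the C3 alcohol cis to both (all-cis triad), and it reduces the aryl ketone as well, whose carbinol configuration is irrelevant because that centre is reoxidised.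

Step 11
Reactants: 18 (2R,3R,5S)-5-{2-[4-(benzyloxy)-3-methoxyphenyl]-2-hydroxyethyl}-2-{[4-(benzyloxy)-3-methoxyphenyl]methyl}oxolan-3-ol
Product: 19 1-[4-(benzyloxy)-3-methoxyphenyl]-2-[(2R,4R,5R)-5-{[4-(benzyloxy)-3-methoxyphenyl]methyl}-4-hydroxyoxolan-2-yl]ethan-1-one (O,O'-dibenzyl renealtin A)
Conditions: MnO2 (activated, 15 equiv), CH2Cl2, rt
Reagents that add atoms: none
Why: Manganese dioxide oxidises benzylic alcohols selectively, so the electron-rich aryl carbinol returns to the ketone while the saturated ring alcohol at C3 is left alone.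

Step 12
Reactants: 19 1-[4-(benzyloxy)-3-methoxyphenyl]-2-[(2R,4R,5R)-5-{[4-(benzyloxy)-3-methoxyphenyl]methyl}-4-hydroxyoxolan-2-yl]ethan-1-one
Product: 20 renealtin A, 1-(4-hydroxy-3-methoxyphenyl)-2-[(2R,4R,5R)-4-hydroxy-5-[(4-hydroxy-3-methoxyphenyl)methyl]oxolan-2-yl]ethan-1-one
Conditions: H2 (1 atm), Pd/C (10 %), EtOAc, rt, stopped after two equivalents of H2
Reagents that add atoms: none
Why: Hydrogenolysis of aryl benzyl ethers over palladium on carbon at atmospheric pressure in a neutral aprotic solvent is much faster than reduction of the electron-rich conjugated aryl ketone, and no base is present that could open the ring at C5 by retro-oxa-Michael reaction.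

**Compound list**

1 | 3-(tert-butyldimethylsilyloxy)glutaric anhydride | CC(C)(C)[Si](C)(C)OC1CC(=O)OC(=O)C1 | starting material
2 | (3S)-3-[(tert-butyldimethylsilyl)oxy]-5-methoxy-5-oxopentanoic acid | COC(=O)C[C@@H](O[Si](C)(C)C(C)(C)C)CC(=O)O | intermediate
3 | 1-(benzyloxy)-4-bromo-2-methoxybenzene | COc1cc(Br)ccc1OCc1ccccc1 | starting material
4 | methyl (3R)-3-[(tert-butyldimethylsilyl)oxy]-5-chloro-5-oxopentanoate (acid chloride) | COC(=O)C[C@@H](O[Si](C)(C)C(C)(C)C)CC(=O)Cl | intermediate
5 | [4-(benzyloxy)-3-methoxyphenyl]lithium | [Li]c1ccc(OCc2ccccc2)c(OC)c1 | intermediate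
6 | [4-(benzyloxy)-3-methoxyphenyl]zinc chloride | Cl[Zn]c1ccc(OCc2ccccc2)c(OC)c1 | intermediate
7 | methyl (3S)-5-[4-(benzyloxy)-3-methoxyphenyl]-3-[(tert-butyldimethylsilyl)oxy]-5-oxopentanoate | COC(=O)C[C@@H](O[Si](C)(C)C(C)(C)C)CC(=O)c1ccc(OCc2ccccc2)c(OC)c1 | intermediate
8 | methyl (3S)-5-[4-(benzyloxy)-3-methoxyphenyl]-3-hydroxy-5-oxopentanoate | COC(=O)C[C@@H](O)CC(=O)c1ccc(OCc2ccccc2)c(OC)c1 | intermediate
9 | [4-(benzyloxy)-3-methoxyphenyl]methanol | COc1cc(CO)ccc1OCc1ccccc1 | starting material
10 | [4-(benzyloxy)-3-methoxyphenyl]methyl 2,2,2-trichloroacetimidate | COc1cc(COC(=N)C(Cl)(Cl)Cl)ccc1OCc1ccccc1 | intermediate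
11 | methyl (3S)-5-[4-(benzyloxy)-3-methoxyphenyl]-3-{[4-(benzyloxy)-3-methoxyphenyl]methoxy}-5-oxopentanoate | COC(=O)C[C@@H](OCc1ccc(OCc2ccccc2)c(OC)c1)CC(=O)c1ccc(OCc2ccccc2)c(OC)c1 | intermediate
12 | (3S)-5-[4-(benzyloxy)-3-methoxyphenyl]-3-{[4-(benzyloxy)-3-methoxyphenyl]methoxy}-5-oxopentanoic acid | OC(=O)C[C@@H](OCc1ccc(OCc2ccccc2)c(OC)c1)CC(=O)c1ccc(OCc2ccccc2)c(OC)c1 | intermediate
13 | isobutyl carbonic anhydride of acid 12 (mixed carbonic anhydride, 3S) | CC(C)COC(=O)OC(=O)C[C@@H](OCc1ccc(OCc2ccccc2)c(OC)c1)CC(=O)c1ccc(OCc2ccccc2)c(OC)c1 | intermediate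
14 | (4S)-6-[4-(benzyloxy)-3-methoxyphenyl]-4-{[4-(benzyloxy)-3-methoxyphenyl]methoxy}-1-diazohexane-2,6-dione | [N-]=[N+]=CC(=O)C[C@@H](OCc1ccc(OCc2ccccc2)c(OC)c1)CC(=O)c1ccc(OCc2ccccc2)c(OC)c1 | intermediate
15 | cyclic oxonium ylide: 1-{[4-(benzyloxy)-3-methoxyphenyl]methyl}-3-oxo-oxolan-1-ium-2-ide carrying the 2-aryl-2-oxoethyl chain on C5 | COc1cc(C[O+]2[CH-]C(=O)C[C@@H]2CC(=O)c2ccc(OCc3ccccc3)c(OC)c2)ccc1OCc1ccccc1 | intermediate
16 | (5S)-5-{2-[4-(benzyloxy)-3-methoxyphenyl]-2-oxoethyl}-2-{[4-(benzyloxy)-3-methoxyphenyl]methyl}oxolan-3-one, mixture of C2 epimers | COc1cc(CC2O[C@@H](CC(=O)c3ccc(OCc4ccccc4)c(OC)c3)CC2=O)ccc1OCc1ccccc1 | intermediate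
17 | (2R,5S)-5-{2-[4-(benzyloxy)-3-methoxyphenyl]-2-oxoethyl}-2-{[4-(benzyloxy)-3-methoxyphenyl]methyl}oxolan-3-one (2,5-cis) | COc1cc(C[C@H]2O[C@@H](CC(=O)c3ccc(OCc4ccccc4)c(OC)c3)CC2=O)ccc1OCc1ccccc1 | intermediate
18 | (2R,3R,5S)-5-{2-[4-(benzyloxy)-3-methoxyphenyl]-2-hydroxyethyl}-2-{[4-(benzyloxy)-3-methoxyphenyl]methyl}oxolan-3-ol, all-cis ring, both carbinol epimers in the side chain | COc1cc(C[C@H]2O[C@@H](CC(O)c3ccc(OCc4ccccc4)c(OC)c3)C[C@H]2O)ccc1OCc1ccccc1 | intermediate
19 | 1-[4-(benzyloxy)-3-methoxyphenyl]-2-[(2R,4R,5R)-5-{[4-(benzyloxy)-3-methoxyphenyl]methyl}-4-hydroxyoxolan-2-yl]ethan-1-one | COc1cc(C[C@H]2O[C@@H](CC(=O)c3ccc(OCc4ccccc4)c(OC)c3)C[C@H]2O)ccc1OCc1ccccc1 | intermediate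
20 | renealtin A | COc1cc(C[C@H]2O[C@@H](CC(=O)c3ccc(O)c(OC)c3)C[C@H]2O)ccc1O | target

**Step count**

Total step count: 12.
Longest linear sequence: 11 steps (steps 1, 2, 3 and 5 to 12, from anhydride 1); step 4 is the one-step side branch.

**Steps most likely to fail**

1. Step 8. The benzyl group may be passed to the enolate oxygen instead of C2 (apparent [1,4]-shift), which the electron-rich 4-alkoxybenzyl group favours by giving the radical pair ion-pair character. Fallback, setting out from 14 and coming back at 16: the carbenoid cyclisation is run as in step 8 and the crude product, then containing the O-benzylated isomer (2R)-2-{2-[4-(benzyloxy)-3-methoxyphenyl]-2-oxoethyl}-4-{[4-(benzyloxy)-3-methoxyphenyl]methoxy}-2,3-dihydrofuran F1 beside 16, is treated with TMSOTf (5 mol %) in CH2Cl2 at −78 °C. The Lewis acid ionises the 4-alkoxybenzyl–oxygen bond of the enol ether and the tight ion pair recombines at C2, a 1,3 oxygen-to-carbon benzyl shift of the kind known for electron-rich benzyl and allyl enol ethers. The C1–C2 bond is thus made by a polar instead of a radical-pair path and the whole material converges on 16.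

2. Step 9. The thermodynamic preference for the cis isomer may be too small to be useful, and enolisation of the aryl ketone with retro-oxa-Michael opening and reclosure at C5 would erode the only stereocentre that carries the absolute configuration. Fallback, setting out from 16 and coming back at 18 (it replaces steps 9 and 10): dynamic kinetic resolution by Noyori–Ikariya asymmetric transfer hydrogenation, RuCl(p-cymene)[(S,S)-TsDPEN] or its enantiomer (whichever is matched to the (2R) epimer), HCO2H/Et3N (5:2), CH2Cl2, rt. The C2 epimers interconvert under the amine buffer while the catalyst is expected to reduce the (2R) ketone faster and from the face that gives the 2,3-cis alcohol. The aryl ketone is reduced at the same time, which removes the possibility of ring opening at C5, and the product is one side-chain epimer of 18, reoxidised as in step 11. This fallback passes through no compound outside the list (F0).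

3. Step 5. The very electron-rich imidate may ionise without being captured by the secondary hydroxyl (rearrangement to the N-benzyl trichloroacetamide, benzylation of the arenes), or the acid may dehydrate the β-hydroxy ketone. Fallback, setting out from 9 (with 8) and coming back at 11: silver-assisted Williamson etherification. Alcohol 9 is converted with PBr3 (Et2O, 0 °C) into 4-(benzyloxy)-1-(bromomethyl)-2-methoxybenzene F2, which is used at once with 8 and Ag2O (4 Å molecular sieves, CH2Cl2, rt, dark). Halide abstraction by silver activates the bromide under essentially neutral conditions, so neither acid nor strong base meets the β-hydroxy ketone.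

**Further compounds**

F1 | step 8 | (2R)-2-{2-[4-(benzyloxy)-3-methoxyphenyl]-2-oxoethyl}-4-{[4-(benzyloxy)-3-methoxyphenyl]methoxy}-2,3-dihydrofuran | COc1cc(COC2=CO[C@@H](CC(=O)c3ccc(OCc4ccccc4)c(OC)c3)C2)ccc1OCc1ccccc1
F0 | step 9 | none | none
F2 | step 5 | 4-(benzyloxy)-1-(bromomethyl)-2-methoxybenzene | COc1cc(CBr)ccc1OCc1ccccc1
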